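**Plan**

- Retrosynthesis cuts, in this order: the ring alkene C4=C5 of the 3,6-dihydro-1,2-dioxine (ring-closing metathesis), the C3–O2 bond (conjugate addition of a hydroperoxide to a dienal), the peroxyketal bond C6–O1 (H2O2 addition to an alkoxyallene) and the C6–hexadecyl bond (allene alkylation).
- Forward: the hexadecyl chain is joined to methoxyallene, the allene becomes a tertiary hydroperoxy ketal, this adds to the dienal to give an open-chain dialkyl peroxide holding every carbon, the aldehyde becomes the methyl ester, and the only ring, O1–O2–C3–C4=C5–C6, is closed last.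
- Enabling feature: C4=C5 is the only C=C and lies between the two sp3 ring carbons C3 and C6, each bonded to one oxygen of the O1–O2 unit, so an open-chain peroxide can carry an alkenyl group on each; a six-membered ring admits only the Z alkene.
- Helpers: a styryl group on C3 steers the hydroperoxide to C3 and leaves as styrene in the ring closure; the terminal CH2 of the allene leaves in the same event.
- Stereochemistry: C3 (S) comes from the (S)-diphenylprolinol silyl ether catalyst. C6 is formed in the open chain without bias and the (6R) epimer is isolated after ring closure; ketalisation on the ring is avoided because axial attack of methanol on the ring cation is expected to favour the (6S) epimer.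

Key step: step 6

Remark on the chemistry: the tertiary hydroperoxide of step 2 is racemic and step 3 does not select between its enantiomers, so the open-chain peroxides of steps 3 to 5 are pairs of epimers at the peroxyketal carbon (left undefined in their SMILES); ring closure gives the target and its C6 epimer, which are separated on silica gel.

Step 1
Reactants: 1 methoxyallene (1-methoxypropa-1,2-diene); 2 1-iodohexadecane
Product: 4 3-methoxynonadeca-1,2-diene, via 1-lithio-1-methoxyallene 3 (not isolated)
Conditions: n-BuLi, THF, −40 °C; then 2, −40 °C to rt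
Reagents that add atoms: none
Why: Alkylation of a lithiated alkoxyallene: n-BuLi removes the allenic hydrogen next to oxygen and the carbanion displaces iodide from the primary iodide at that carbon (SN2), forming no stereocentre.

Step 2
Reactants: 4 3-methoxynonadeca-1,2-diene
Product: 5 (±)-3-hydroperoxy-3-methoxynonadec-1-ene
Conditions: H2O2 (anhydrous, in Et2O, excess), PPTS (cat.), 0 °C
Reagents that add atoms: hydrogen peroxide, OO
Why: Acid-catalysed peroxyketal formation from an enol ether (here an alkoxyallene): protonation at the central allene carbon gives a methoxy-stabilised allyl cation that H2O2, in excess to prevent a second addition, captures at the oxygen-bearing carbon, so the new stereocentre is formed racemic.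

Step 3
Reactants: 5 (±)-3-hydroperoxy-3-methoxynonadec-1-ene; 6 (2E,4E)-5-phenylpenta-2,4-dienal
Product: 7 (3S,4E)-3-[(3-methoxynonadec-1-en-3-yl)peroxy]-5-phenylpent-4-enal (pair of epimers at the peroxyketal carbon C3′)
Conditions: (S)-2-[diphenyl(trimethylsilyloxy)methyl]pyrrolidine (10 mol %), PhCO2H (10 mol %), toluene, 0 °C
Reagents that add atoms: none
Why: Amine-catalysed asymmetric oxa-Michael addition of a hydroperoxide to an enal through its iminium ion: the phenyl group at C5 keeps the attack at C3 (attack at C5 would break the styrene conjugation), the diphenyl(silyloxy)methyl group of the (S)-catalyst blocks one face of the E, s-trans iminium ion so that oxygen adds to the open face and sets C3 as (S), and the racemic hydroperoxide is taken up without selection so both epimers at C3′ form.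

Step 4
Reactants: 7 (3S,4E)-3-[(3-methoxynonadec-1-en-3-yl)peroxy]-5-phenylpent-4-enal
Product: 8 (3S,4E)-3-[(3-methoxynonadec-1-en-3-yl)peroxy]-5-phenylpent-4-enoic acid (pair of epimers at C3′)
Conditions: NaClO2, NaH2PO4, 2-methylbut-2-ene, t-BuOH/H2O, 0 °C
Reagents that add atoms: sodium chlorite, [Na+].[O-]Cl=O
Why: Pinnick oxidation: chlorous acid adds to the aldehyde and fragments to the carboxylic acid and HOCl (trapped by 2-methylbut-2-ene), while the phosphate buffer and low temperature should spare the acid-labile allylic peroxyketal, the O–O bond and both alkenes, and no stereocentre is touched.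

Step 5
Reactants: 8 (3S,4E)-3-[(3-methoxynonadec-1-en-3-yl)peroxy]-5-phenylpent-4-enoic acid
Product: 9 methyl (3S,4E)-3-[(3-methoxynonadec-1-en-3-yl)peroxy]-5-phenylpent-4-enoate (pair of epimers at C3′)
Conditions: TMSCHN2, toluene/MeOH, 0 °C
Reagents that add atoms: (trimethylsilyl)diazomethane, C[Si](C)(C)C=[N+]=[N-]
Why: Methyl ester formation with TMS-diazomethane in methanol (O-alkylation of the carboxylate) is neutral, so neither β-elimination of the peroxide nor ionisation of the peroxyketal should occur and both stereocentres stay untouched.

Step 6
Reactants: 9 methyl (3S,4E)-3-[(3-methoxynonadec-1-en-3-yl)peroxy]-5-phenylpent-4-enoate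
Product: 10 methyl 2-[(3S,6R)-6-hexadecyl-6-methoxy-3,6-dihydro-1,2-dioxin-3-yl]acetate (target)
Conditions: second-generation Grubbs catalyst RuCl2(H2IMes)(PCy3)(=CHPh) (5 mol %), 1,4-benzoquinone (10 mol %), CH2Cl2 (5 mM), 40 °C; then chromatography on silica gel
Reagents that add atoms: none
Why: Ring-closing olefin metathesis: the ruthenium alkylidene exchanges onto one alkene of 9, adds across the other through a ruthenacyclobutane, and cycloreversion forms C4=C5 and releases styrene. The closest known reaction types are ring closure of diene acetals to 2-alkoxy-3,6-dihydro-2H-pyrans and olefin metathesis of dienes that contain a dialkyl peroxide, which ruthenium carbenes tolerate. The 1,2-dioxine ring closes as a six-membered ring by joining the two alkene carbons attached to C3 and C6 across the C3–O2–O1–C6 tether, and this ring size allows only the Z alkene. No stereocentre is formed and C3 and C6 keep their configurations because the medium is neutral and free of base, so the (3′R) epimer of 9 should give 10 and the (3′S) epimer the (3S,6S) epimer, which is removed on silica gel. The step needs chemoselectivity for C=C over the O–O bond and over double-bond migration; the peroxide is dialkyl (no O–H), C6 carries no hydrogen, benzoquinone intercepts ruthenium hydrides and high dilution suppresses dimer formation.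

**Compound list**

1 | methoxyallene (1-methoxypropa-1,2-diene) | COC=C=C | starting material
2 | 1-iodohexadecane | CCCCCCCCCCCCCCCCI | starting material
3 | 1-lithio-1-methoxyallene | [Li]C(OC)=C=C | intermediate
4 | 3-methoxynonadeca-1,2-diene | C=C=C(OC)CCCCCCCCCCCCCCCC | intermediate
5 | (±)-3-hydroperoxy-3-methoxynonadec-1-ene (racemate) | C=CC(OC)(OO)CCCCCCCCCCCCCCCC | intermediate
6 | (2E,4E)-5-phenylpenta-2,4-dienal | O=C/C=C/C=C/c1ccccc1 | starting material
7 | (3S,4E)-3-[(3-methoxynonadec-1-en-3-yl)peroxy]-5-phenylpent-4-enal, pair of epimers at C3′ | c1ccccc1/C=C/[C@H](CC=O)OOC(OC)(C=C)CCCCCCCCCCCCCCCC | intermediate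
8 | (3S,4E)-3-[(3-methoxynonadec-1-en-3-yl)peroxy]-5-phenylpent-4-enoic acid, pair of epimers at C3′ | c1ccccc1/C=C/[C@H](CC(=O)O)OOC(OC)(C=C)CCCCCCCCCCCCCCCC | intermediate
9 | methyl (3S,4E)-3-[(3-methoxynonadec-1-en-3-yl)peroxy]-5-phenylpent-4-enoate, pair of epimers at C3′ | c1ccccc1/C=C/[C@H](CC(=O)OC)OOC(OC)(C=C)CCCCCCCCCCCCCCCC | intermediate
10 | methyl 2-[(3S,6R)-6-hexadecyl-6-methoxy-3,6-dihydro-1,2-dioxin-3-yl]acetate | CCCCCCCCCCCCCCCC[C@]1(OC)C=C[C@H](CC(=O)OC)OO1 | target

Total step count: 6. Longest linear sequence: 6 steps (1 → 4 → 5 → 7 → 8 → 9 → 10).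

**Steps most likely to fail**

Step 3. The enamine left on the catalyst after the addition may attack the O–O bond (epoxide formation with loss of the ketal fragment), and the hindered tertiary hydroperoxide may add so slowly that reversal of the addition competes. The fallback sets out from 6 and comes back at 9: the C3–O bond is made with a small α-methoxy hydroperoxide of the kind established for this addition, and the C6 fragment is attached afterwards. 2-Methoxypropene and ethereal H2O2 (PPTS) would give 2-hydroperoxy-2-methoxypropane F1. Addition of F1 to 6 under the conditions of step 3 would give (3S,4E)-3-[(2-methoxypropan-2-yl)peroxy]-5-phenylpent-4-enal F2. Chlorite oxidation would give (3S,4E)-3-[(2-methoxypropan-2-yl)peroxy]-5-phenylpent-4-enoic acid F3, and TMSCHN2 its ester, methyl (3S,4E)-3-[(2-methoxypropan-2-yl)peroxy]-5-phenylpent-4-enoate F4. Aqueous acetic acid in THF would free methyl (3S,4E)-3-hydroperoxy-5-phenylpent-4-enoate F5, and PPTS-catalysed addition of F5 to allene 4 in CH2Cl2 would give 9.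

Step 6. The ruthenium alkylidene may fail to engage the vinyl group on the fully substituted, doubly oxygenated C6, so that ring closure is slow and alkene migration or catalyst loss takes over. The fallback sets out from 9 (with 4) and comes back at 10: the hindered vinyl group is left untouched and the ring is closed through the C6–O1 bond instead. Dilute aqueous acid would hydrolyse 4 to nonadec-1-en-3-one F6. Cross-metathesis of the styryl group of 9 with F6 (second-generation Hoveyda–Grubbs catalyst RuCl2(H2IMes)(=CH-C6H4-2-OiPr), CH2Cl2, 40 °C) would give methyl (3S,4E)-3-[(3-methoxynonadec-1-en-3-yl)peroxy]-6-oxodocos-4-enoate F7, in which the peroxyketal protects the hydroperoxide. Aqueous acetic acid in THF would free methyl (3S,4E)-3-hydroperoxy-6-oxodocos-4-enoate F8. Sensitised irradiation would isomerise the enone to methyl (3S,4Z)-3-hydroperoxy-6-oxodocos-4-enoate F9, which should close to the cyclic hemiketal methyl 2-[(3S)-6-hexadecyl-6-hydroxy-3,6-dihydro-1,2-dioxin-3-yl]acetate F10. CSA in methanol would then give 10 after the same separation from its C6 epimer, with a less favourable epimer distribution expected than in the main route.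

Step 2. The methoxyallyl cation may be captured at its terminal carbon, or the product hydroperoxide may add to a second molecule of allene to give a symmetrical bis-ketal peroxide. The fallback sets out from 4 and comes back at 5: the ketal carbon is first fixed as a stable dimethyl ketal and the hydroperoxide is introduced by exchange under equilibrating conditions. Methanol and PPTS would convert 4 into 3,3-dimethoxynonadec-1-ene F11, which is purified; ethereal H2O2 with an acid catalyst would then exchange one methoxy group for OOH to give 5.

**Further compounds**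

F1 | step 3 | 2-hydroperoxy-2-methoxypropane | COC(C)(C)OO
F2 | step 3 | (3S,4E)-3-[(2-methoxypropan-2-yl)peroxy]-5-phenylpent-4-enal | c1ccccc1/C=C/[C@H](CC=O)OOC(C)(C)OC
F3 | step 3 | (3S,4E)-3-[(2-methoxypropan-2-yl)peroxy]-5-phenylpent-4-enoic acid | c1ccccc1/C=C/[C@H](CC(=O)O)OOC(C)(C)OC
F4 | step 3 | methyl (3S,4E)-3-[(2-methoxypropan-2-yl)peroxy]-5-phenylpent-4-enoate | c1ccccc1/C=C/[C@H](CC(=O)OC)OOC(C)(C)OC
F5 | step 3 | methyl (3S,4E)-3-hydroperoxy-5-phenylpent-4-enoate | c1ccccc1/C=C/[C@H](CC(=O)OC)OO
F6 | step 6 | nonadec-1-en-3-one | C=CC(=O)CCCCCCCCCCCCCCCC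
F7 | step 6 | methyl (3S,4E)-3-[(3-methoxynonadec-1-en-3-yl)peroxy]-6-oxodocos-4-enoate, pair of epimers at C3′ | CCCCCCCCCCCCCCCCC(=O)/C=C/[C@H](CC(=O)OC)OOC(OC)(C=C)CCCCCCCCCCCCCCCC
F8 | step 6 | methyl (3S,4E)-3-hydroperoxy-6-oxodocos-4-enoate | CCCCCCCCCCCCCCCCC(=O)/C=C/[C@H](CC(=O)OC)OO
F9 | step 6 | methyl (3S,4Z)-3-hydroperoxy-6-oxodocos-4-enoate | CCCCCCCCCCCCCCCCC(=O)/C=C\[C@H](CC(=O)OC)OO
F10 | step 6 | methyl 2-[(3S)-6-hexadecyl-6-hydroxy-3,6-dihydro-1,2-dioxin-3-yl]acetate, both C6 epimers | CCCCCCCCCCCCCCCCC1(O)C=C[C@H](CC(=O)OC)OO1
F11 | step 2 | 3,3-dimethoxynonadec-1-ene | C=CC(OC)(OC)CCCCCCCCCCCCCCCC
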